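The route rests on disconnecting C9–C10: ring C (C6–C7–C8–C9–C10) is closed late on a ring A–cyclobutane bicycle by dirhodium-carbenoid C–H insertion. The step exploits the tertiary C10–H of the cyclobutane (C1–C5–C6–C10), which lies endo and cis to the C6 side chain; in one operation it forms C9–C10, closes ring C and creates quaternary C10 with retention, giving the cis-syn-cis core. The precursor is the ring-A-fused cyclobutane with exo C14, endo C10–H and, on C6, exo O6 and the endo chain C7(O)–C8(=O)–C9H=N2, with O6 and O7 bridged as an acetonide so that C8 is held cis to C10.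

Key step: step 10

Remark on numbering: atoms are numbered as in the target (cyclobutane C1–C5–C6–C10; ring A C1–C2–C3–C4–C5; ring C C6–C7–C8–C9–C10; lactone C6–O–C12(=O)–C11(C13)=C7; C14 on C10, C15 on C4); exo is the cyclobutane face of H1 and H5, endo the face of ring A, and the outer face of ring C is the one that carries O6 and C14.

Remark on design: C7 is a temporary stereocentre and is taken with O7 cis to O6 (from the E-enoate), because an O7 substituent on the inner face of ring C would be pressed against C15 during ring closure and could not be bridged to O6; O4 is carried as a TBS ether so that the acetonide can later be removed by acid. Compound 22 is assumed to be a catalogue item.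

Step 1
Reactants: 1 (S)-4-(tert-butyldimethylsilyloxy)cyclopent-2-en-1-one
Product: 2 (1R,4S)-4-(tert-butyldimethylsilyloxy)-1-methylcyclopent-2-en-1-ol (OH cis to OTBS)
Conditions: MeLi, Et2O, −78 °C; then H2O
Reagents that add atoms: methyllithium, [Li]C
Why: 1,2-addition of the organolithium to the enone carbonyl should occur anti to the C2 silyloxy group, so that O4 ends up cis to O2 and C15 trans to it (substrate-controlled carbonyl addition).

Step 2
Reactants: 2 cis-alcohol
Product: 3 (3R,5S)-3,5-bis(tert-butyldimethylsilyloxy)-3-methylcyclopent-1-ene (both silyloxy groups on one face)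
Conditions: TBSOTf, 2,6-lutidine, CH2Cl2, 0 °C to rt
Reagents that add atoms: tert-butyldimethylsilyl trifluoromethanesulfonate, CC(C)(C)[Si](C)(C)OS(=O)(=O)C(F)(F)F
Why: silyl triflate with a hindered pyridine base silylates tertiary alcohols (silyl ether formation), and the two silyloxy groups then shield one face of the alkene.

Step 3
Reactants: 3 bis-silyl ether; 4 2-chloropropanoyl chloride
Product: 6 10-chloro-10-methyl cyclobutanone (C6 ketone; Cl exo; C14 endo; ring A cis-fused), via chloro(methyl)ketene 5 (not isolated)
Conditions: Et3N, hexane, reflux, slow addition of 4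
Reagents that add atoms: none
Why: dehydrochlorination of 4 gives ketene 5, which should undergo thermal [2+2] ketene–alkene cycloaddition anti to both silyloxy groups (setting H1 and H5 cis to O2 and O4), with the substituted ketene carbon bonding to C1, away from quaternary C4, and the carbonyl carbon to C5, while C10 is set only provisionally.

Step 4
Reactants: 6 chlorocyclobutanone
Product: 8 exo-methyl cyclobutanone (C14 exo; H10 endo), via endo-methyl ketone 7 (not isolated)
Conditions: Zn, NH4Cl, MeOH, rt; then DBU (cat.), CH2Cl2, rt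
Reagents that add atoms: none
Why: zinc-mediated reductive dehalogenation of the α-chloroketone is followed by base equilibration through the C10 enolate (C5 cannot enolise, since a double bond at the ring fusion is too strained), which should place C14 on the less crowded exo face and so fix C10–H as endo.

Step 5
Reactants: 8 exo-methyl cyclobutanone; 9 triethyl phosphonoacetate
Product: 10 (E)-ethyl 2-(cyclobutylidene)acetate, C6=C7 with the ester cis to C10
Conditions: NaH, THF, 0 °C to 50 °C
Reagents that add atoms: none
Why: Horner–Wadsworth–Emmons olefination of the electrophilic cyclobutanone, in which the ester should settle on the C10 side of the alkene, away from C5 and the quaternary C4 with its endo methyl.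

Step 6
Reactants: 10 (E)-enoate
Product: 11 diol ester (O6 exo on C6; C7 endo with OH; C7 configured so that O7 is cis to O6 when C8 faces C10)
Conditions: OsO4 (cat.), NMO, acetone/H2O, rt
Reagents that add atoms: osmium tetroxide, O=[Os](=O)(=O)=O; N-methylmorpholine N-oxide, C[N+]1([O-])CCOCC1
Why: catalytic syn-dihydroxylation (Upjohn conditions) of the alkylidenecyclobutane should occur from the exo face, opposite ring A and C15, which sets O6 exo and, by syn addition to the E-alkene, the C7 configuration.

Step 7
Reactants: 11 diol ester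
Product: 12 acetonide ester (dioxolane over O6 and O7; ester cis to C10 on the dioxolane)
Conditions: 2,2-dimethoxypropane, PPTS, CH2Cl2, rt
Reagents that add atoms: 2,2-dimethoxypropane, COC(C)(C)OC
Why: acid-catalysed transketalisation of the syn diol (acetonide formation) gives a dioxolane whose ketal carbon carries no hydrogen and whose geometry keeps C8 on the C10 side.

Step 8
Reactants: 12 acetonide ester
Product: 13 acetonide carboxylic acid
Conditions: LiOH, THF/MeOH/H2O, rt; then 1 M HCl to pH 4, 0 °C
Reagents that add atoms: lithium hydroxide, [Li+].[OH-]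
Why: saponification of the ethyl ester leaves the acetonide and both silyl ethers untouched.

Step 9
Reactants: 13 acetonide acid
Product: 15 diazoketone (C7 in the dioxolane; C8 carbonyl; C9 diazo), via acid chloride 14 (not isolated)
Conditions: 1-chloro-N,N,2-trimethylprop-1-en-1-amine, CH2Cl2, 0 °C; then CH2N2 (excess), Et2O, 0 °C
Reagents that add atoms: diazomethane, C=[N+]=[N-]; 1-chloro-N,N,2-trimethylprop-1-en-1-amine (chlorine of 14 only), CC(C)=C(Cl)N(C)C
Why: neutral acid chloride formation with the α-chloroenamine followed by acylation of diazomethane (Arndt–Eistert-type diazoketone synthesis), the excess diazomethane taking up the HCl.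

Step 10
Reactants: 15 diazoketone
Product: 16 tetracyclic C8 ketone (cis-syn-cis rings A, cyclobutane and C; quaternary C10; O6/O7 acetonide on the outer face of ring C)
Conditions: Rh2(OAc)4 (2 mol %), CH2Cl2, 40 °C, slow addition of 15
Reagents that add atoms: none
Why: Rh2(OAc)4 expels N2 from the diazoketone to give an electrophilic rhodium carbenoid at C9, which inserts into the C10–H bond through a concerted, asynchronous three-centre transition state. The closest known reaction type is the dirhodium-carbenoid 1,5 C–H insertion of α-diazoketones into tertiary C–H bonds, which gives cyclopentanones with a quaternary carbon and retention of configuration. Ring C closes by C9–C10 bond formation through a five-membered transition state (C9, C8, C7, C6, C10), cis-fused both to the cyclobutane and to the dioxolane. The only new stereocentre, quaternary C10, is controlled by retention: C10–H is endo and cis to the C6 chain (from steps 4 and 6), so C9 replaces H on the endo face and C14 stays exo, which makes the tricycle cis-syn-cis. The step needs site selectivity for C10–H over C5–H, C14–H3, the ketal methyls and ylide formation at oxygen; the dioxolane holds C8 on the C10 side of its ring while H5 lies on the far face, only C10–H completes a five-membered ring, the ketal carbon has no hydrogen and no freely rotating ether oxygen sits five atoms from C9. The main liability is that C10–H is a cyclobutane methine β to O6 and therefore electronically deactivated, which slow addition of 15 should offset by suppressing carbene dimerisation.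

Step 11
Reactants: 16 tetracyclic ketone
Product: 17 C8 alcohol (O8 on the outer face of ring C, cis to O7, O6 and C14)
Conditions: NaBH4, MeOH, −40 °C to 0 °C
Reagents that add atoms: none
Why: hydride reduction of the cyclopentanone should occur anti to the adjacent C7–O7 bond and away from the dioxolane and C14 on the outer face, as is usual for acetonide-fused cyclopentanones, which gives O8 cis to O7 as in the target.

Step 12
Reactants: 17 C8 alcohol; 18 tigloyl chloride ((E)-2-methylbut-2-enoyl chloride)
Product: 19 C8 tiglate acetonide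
Conditions: Et3N, DMAP, CH2Cl2, 0 °C to rt
Reagents that add atoms: none
Why: DMAP-catalysed acylation of the secondary alcohol by the acid chloride (esterification) installs the tiglate without touching its E-alkene or the C8 configuration.

Step 13
Reactants: 19 tiglate acetonide
Product: 20 tiglate C6,C7-diol
Conditions: AcOH/THF/H2O (3:1:1), 40 °C
Reagents that add atoms: none
Why: mild acid hydrolysis of the crowded dioxolane (acetal cleavage) should spare the secondary and tertiary TBS ethers and the hindered conjugated ester, which migrates only slowly under acid.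

Step 14
Reactants: 20 tiglate diol
Product: 21 C7 ketone with free tertiary C6 hydroxyl (ketol)
Conditions: Dess–Martin periodinane, NaHCO3, CH2Cl2, 0 °C to rt
Reagents that add atoms: none
Why: Dess–Martin oxidation converts the secondary C7 alcohol into the ketone under buffered, non-basic conditions, the tertiary C6 alcohol cannot be oxidised, and the ketol is used at once to avoid an acyloin shift of the cyclobutanol.

Step 15
Reactants: 22 trimethyl 2-phosphonoacrylate (methyl 2-(dimethoxyphosphoryl)acrylate); 23 4-methoxybenzyl alcohol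
Product: 24 methyl 2-(dimethoxyphosphoryl)-3-(4-methoxybenzyloxy)propanoate (racemic)
Conditions: NaH (10 mol %), THF, 0 °C
Reagents that add atoms: none
Why: base-catalysed oxa-Michael addition of the alkoxide to the doubly activated acrylate, the phosphonate-stabilised carbanion being protonated by the alcohol so that the base turns over.

Step 16
Reactants: 24 phosphonate methyl ester
Product: 25 2-(dimethoxyphosphoryl)-3-(4-methoxybenzyloxy)propanoic acid (racemic)
Conditions: LiOH (1.05 equiv), THF/H2O, 0 °C; then 1 M HCl
Reagents that add atoms: lithium hydroxide, [Li+].[OH-]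
Why: selective saponification of the carboxylic methyl ester beside the phosphonate esters, the carboxylate formed shutting down α-deprotonation and hence retro-Michael loss of the alkoxide.

Step 17
Reactants: 21 ketol; 25 phosphonate acid
Product: 26 C6 phosphonoacetate ester of the ketol (mixture at the phosphonate carbon)
Conditions: DCC, DMAP, CH2Cl2, 0 °C to rt
Reagents that add atoms: none
Why: Steglich esterification, which for phosphonoacetic acids can run through a reactive phosphonoketene, should reach the hindered tertiary C6 hydroxyl under neutral conditions, and the phosphonate carbon it leaves unassigned becomes sp2 in the next step.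

Step 18
Reactants: 26 phosphonoacetate ester
Product: 27 butenolide with C13 4-methoxybenzyl ether, C8 tiglate and C2, C4 TBS ethers
Conditions: NaH (1.05 equiv), THF, 0 °C
Reagents that add atoms: none
Why: intramolecular Horner–Wadsworth–Emmons reaction of the phosphonate carbanion with the adjacent C7 ketone closes the butenolide (C7=C11) and removes the C7 stereocentre, five-ring closure being expected to outrun β-elimination of the poor alkoxide leaving group.

Step 19
Reactants: 27 protected butenolide
Product: 28 C13 primary alcohol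
Conditions: DDQ, CH2Cl2/pH 7 buffer, 0 °C to rt
Reagents that add atoms: none
Why: oxidative cleavage of the 4-methoxybenzyl ether by DDQ (benzylic oxidation to the oxocarbenium ion and hydrolysis) spares silyl ethers, tiglate and butenolide.

Step 20
Reactants: 28 C13 alcohol
Product: 29 C2, C4, C13 triol
Conditions: aq. HF, MeCN, rt
Reagents that add atoms: none
Why: desilylation with aqueous HF in acetonitrile removes the secondary and the hindered tertiary TBS ether without touching the esters.

Step 21
Reactants: 29 triol
Product: 30 target CNP0210373.1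
Conditions: Ac2O, pyridine, DMAP (cat.), 0 °C
Reagents that add atoms: acetic anhydride, CC(=O)OC(C)=O
Why: chemoselective acylation esterifies the primary C13 and secondary C2 hydroxyls, while the tertiary C4 hydroxyl is too hindered to react under these conditions.

Compound list
1 | (S)-4-(tert-butyldimethylsilyloxy)cyclopent-2-en-1-one | O=C1C=C[C@@H](O[Si](C)(C)C(C)(C)C)C1 | starting material
2 | (1R,4S)-4-(tert-butyldimethylsilyloxy)-1-methylcyclopent-2-en-1-ol | C[C@]1(O)C=C[C@@H](O[Si](C)(C)C(C)(C)C)C1 | intermediate
3 | (3R,5S)-3,5-bis(tert-butyldimethylsilyloxy)-3-methylcyclopent-1-ene | C[C@]1(O[Si](C)(C)C(C)(C)C)C=C[C@@H](O[Si](C)(C)C(C)(C)C)C1 | intermediate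
4 | 2-chloropropanoyl chloride (racemic) | CC(Cl)C(Cl)=O | starting material
5 | chloro(methyl)ketene | CC(Cl)=C=O | intermediate
6 | 10-chloro-10-methyl cyclobutanone: cis-fused ring A/cyclobutane, C6 ketone, Cl exo, C14 endo, 2- and 4-OTBS cis to H1/H5, C15 on the cyclobutane side | C[C@]1(Cl)[C@@H]2[C@@H](O[Si](C)(C)C(C)(C)C)C[C@@](C)(O[Si](C)(C)C(C)(C)C)[C@@H]2C1=O | intermediate
7 | endo-methyl cyclobutanone (C10 epimer of 8) | C[C@@H]1[C@@H]2[C@@H](O[Si](C)(C)C(C)(C)C)C[C@@](C)(O[Si](C)(C)C(C)(C)C)[C@@H]2C1=O | intermediate
8 | exo-methyl cyclobutanone (C14 exo, H10 endo) | C[C@H]1[C@@H]2[C@@H](O[Si](C)(C)C(C)(C)C)C[C@@](C)(O[Si](C)(C)C(C)(C)C)[C@@H]2C1=O | intermediate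
9 | triethyl phosphonoacetate | CCOC(=O)CP(=O)(OCC)OCC | starting material
10 | (E)-enoate, C6=C7 with ester cis to C10 | CCOC(=O)/C=C1\[C@@H](C)[C@@H]2[C@@H](O[Si](C)(C)C(C)(C)C)C[C@@](C)(O[Si](C)(C)C(C)(C)C)[C@@H]21 | intermediate
11 | diol ester, O6 exo, C7 endo with OH | C[C@H]1[C@@H]2[C@@H](O[Si](C)(C)C(C)(C)C)C[C@@](C)(O[Si](C)(C)C(C)(C)C)[C@@H]2[C@]1(O)[C@@H](O)C(=O)OCC | intermediate
12 | acetonide ethyl ester, ester cis to C10 on the dioxolane | C[C@H]1[C@@H]2[C@@H](O[Si](C)(C)C(C)(C)C)C[C@@](C)(O[Si](C)(C)C(C)(C)C)[C@@H]2[C@@]13OC(C)(C)O[C@H]3C(=O)OCC | intermediate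
13 | acetonide carboxylic acid | C[C@H]1[C@@H]2[C@@H](O[Si](C)(C)C(C)(C)C)C[C@@](C)(O[Si](C)(C)C(C)(C)C)[C@@H]2[C@@]13OC(C)(C)O[C@H]3C(=O)O | intermediate
14 | acetonide acid chloride | C[C@H]1[C@@H]2[C@@H](O[Si](C)(C)C(C)(C)C)C[C@@](C)(O[Si](C)(C)C(C)(C)C)[C@@H]2[C@@]13OC(C)(C)O[C@H]3C(Cl)=O | intermediate
15 | diazoketone, precursor of the key step | C[C@H]1[C@@H]2[C@@H](O[Si](C)(C)C(C)(C)C)C[C@@](C)(O[Si](C)(C)C(C)(C)C)[C@@H]2[C@@]13OC(C)(C)O[C@H]3C(=O)C=[N+]=[N-] | intermediate
16 | tetracyclic C8 ketone, product of the key step | O=C1C[C@]2(C)[C@@H]3[C@@H](O[Si](C)(C)C(C)(C)C)C[C@@](C)(O[Si](C)(C)C(C)(C)C)[C@@H]3[C@@]24OC(C)(C)O[C@@H]14 | intermediate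
17 | C8 alcohol, O8 cis to O7 | O[C@H]1C[C@]2(C)[C@@H]3[C@@H](O[Si](C)(C)C(C)(C)C)C[C@@](C)(O[Si](C)(C)C(C)(C)C)[C@@H]3[C@@]24OC(C)(C)O[C@@H]14 | intermediate
18 | tigloyl chloride, (E)-2-methylbut-2-enoyl chloride | C/C=C(\C)C(Cl)=O | starting material
19 | C8 tiglate acetonide | C/C=C(\C)C(=O)O[C@H]1C[C@]2(C)[C@@H]3[C@@H](O[Si](C)(C)C(C)(C)C)C[C@@](C)(O[Si](C)(C)C(C)(C)C)[C@@H]3[C@@]24OC(C)(C)O[C@@H]14 | intermediate
20 | C8 tiglate C6,C7-diol | C/C=C(\C)C(=O)O[C@H]1C[C@]2(C)[C@@H]3[C@@H](O[Si](C)(C)C(C)(C)C)C[C@@](C)(O[Si](C)(C)C(C)(C)C)[C@@H]3[C@]2(O)[C@H]1O | intermediate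
21 | C8 tiglate C7-ketone C6-ol | C/C=C(\C)C(=O)O[C@H]1C[C@]2(C)[C@@H]3[C@@H](O[Si](C)(C)C(C)(C)C)C[C@@](C)(O[Si](C)(C)C(C)(C)C)[C@@H]3[C@]2(O)C1=O | intermediate
22 | trimethyl 2-phosphonoacrylate | C=C(C(=O)OC)P(=O)(OC)OC | starting material
23 | 4-methoxybenzyl alcohol | COc1ccc(CO)cc1 | starting material
24 | methyl 2-(dimethoxyphosphoryl)-3-(4-methoxybenzyloxy)propanoate | COC(=O)C(COCc1ccc(OC)cc1)P(=O)(OC)OC | intermediate
25 | 2-(dimethoxyphosphoryl)-3-(4-methoxybenzyloxy)propanoic acid | OC(=O)C(COCc1ccc(OC)cc1)P(=O)(OC)OC | intermediate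
26 | C6 phosphonoacetate ester of ketol 21 | C/C=C(\C)C(=O)O[C@H]1C[C@]2(C)[C@@H]3[C@@H](O[Si](C)(C)C(C)(C)C)C[C@@](C)(O[Si](C)(C)C(C)(C)C)[C@@H]3[C@]2(OC(=O)C(COCc4ccc(OC)cc4)P(=O)(OC)OC)C1=O | intermediate
27 | butenolide with C13 4-methoxybenzyl ether | C/C=C(\C)C(=O)O[C@H]1C[C@]2(C)[C@@H]3[C@@H](O[Si](C)(C)C(C)(C)C)C[C@@](C)(O[Si](C)(C)C(C)(C)C)[C@@H]3[C@@]23OC(=O)C(COCc4ccc(OC)cc4)=C13 | intermediate
28 | butenolide C13 alcohol | C/C=C(\C)C(=O)O[C@H]1C[C@]2(C)[C@@H]3[C@@H](O[Si](C)(C)C(C)(C)C)C[C@@](C)(O[Si](C)(C)C(C)(C)C)[C@@H]3[C@@]23OC(=O)C(CO)=C13 | intermediate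
29 | C2, C4, C13 triol | C/C=C(\C)C(=O)O[C@H]1C[C@]2(C)[C@@H]3[C@@H](O)C[C@@](C)(O)[C@@H]3[C@@]23OC(=O)C(CO)=C13 | intermediate
30 | CNP0210373.1 | C/C=C(\C)C(=O)O[C@H]1C[C@]2(C)[C@@H]3[C@@H](OC(C)=O)C[C@@](C)(O)[C@@H]3[C@@]23OC(=O)C(COC(C)=O)=C13 | target

Total step count: 21. Longest linear sequence: 19 (steps 1–14 and 17–21; steps 15 and 16 make the phosphonate acid).

Steps most likely to fail

Step 10. The carbenoid may be consumed by dimerisation, by attack of a dioxolane oxygen or by insertion into a ketal methyl group before it reaches C10–H. That bond is deactivated by the β-oxygen O6 and by the s-character of a cyclobutane C–H bond. The fallback changes the reactive species from a diazomethyl ketone to a diazo β-keto ester, whose acceptor/acceptor carbenoid is longer-lived and more discriminating; it sets out from acid 13 and returns at ketone 16. Acid 13 would be activated with 1,1'-carbonyldiimidazole and condensed with Mg(O2CCH2CO2Me)2 in THF to give the methyl β-keto ester F1. Diazo transfer with 4-acetamidobenzenesulfonyl azide and Et3N in MeCN would give the α-diazo-β-keto ester F2. Rh2(OAc)4 in CH2Cl2 at 40 °C should then insert into C10–H to give the ring C β-keto ester F3. Krapcho demethoxycarbonylation with LiCl in wet DMSO at 130 °C would deliver 16.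

Step 3. The cycloaddition of the alkylhaloketene to an alkene deactivated by two allylic oxygens may be slow, so that ketene oligomerisation competes, and the regioselectivity between C1 and C5 may erode. The fallback sets out from bis-silyl ether 3 and returns at ketone 8. The more electrophilic and bulkier dichloroketene (Cl3CCOCl, Zn(Cu), Et2O/DME) would give the dichlorocyclobutanone F4. Zn and NH4Cl in MeOH would remove both chlorines to give the parent cyclobutanone F5. Kinetic deprotonation at C10 with LiN(SiMe3)2 in THF at −78 °C and methylation with MeI from the exo face would give 8 directly.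

Step 11. Facial selectivity may be poor or reversed: if the cleft between rings A and C is more congested than the dioxolane side, hydride is delivered from the outer face and the C8 epimer forms. The fallback accepts that epimer and inverts it during ester formation; it sets out from ketone 16 and returns at tiglate 19. Reduction of 16 (LiBH(s-Bu)3 would favour outer-face attack) gives the epimeric C8 alcohol F6. Tf2O and pyridine in CH2Cl2 at −20 °C would convert it into the C8 triflate F7. SN2 displacement with cesium (E)-2-methylbut-2-enoate and 18-crown-6 in toluene, from the face that the hydride showed to be open, would give 19 with inversion and make step 12 unnecessary.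

Further compounds
F1 | step 10 | methyl β-keto ester from acid 13 | C[C@H]1[C@@H]2[C@@H](O[Si](C)(C)C(C)(C)C)C[C@@](C)(O[Si](C)(C)C(C)(C)C)[C@@H]2[C@@]13OC(C)(C)O[C@H]3C(=O)CC(=O)OC
F2 | step 10 | α-diazo-β-keto ester | C[C@H]1[C@@H]2[C@@H](O[Si](C)(C)C(C)(C)C)C[C@@](C)(O[Si](C)(C)C(C)(C)C)[C@@H]2[C@@]13OC(C)(C)O[C@H]3C(=O)C(=[N+]=[N-])C(=O)OC
F3 | step 10 | ring C β-keto ester (methyl ester on C9) | COC(=O)C1[C@]2(C)[C@@H]3[C@@H](O[Si](C)(C)C(C)(C)C)C[C@@](C)(O[Si](C)(C)C(C)(C)C)[C@@H]3[C@@]24OC(C)(C)O[C@H]4C1=O
F4 | step 3 | 10,10-dichlorocyclobutanone | ClC1(Cl)[C@@H]2[C@@H](O[Si](C)(C)C(C)(C)C)C[C@@](C)(O[Si](C)(C)C(C)(C)C)[C@@H]2C1=O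
F5 | step 3 | parent cyclobutanone (C10 methylene) | C1[C@@H]2[C@@H](O[Si](C)(C)C(C)(C)C)C[C@@](C)(O[Si](C)(C)C(C)(C)C)[C@@H]2C1=O
F6 | step 11 | epimeric C8 alcohol (O8 on the inner face) | O[C@@H]1C[C@]2(C)[C@@H]3[C@@H](O[Si](C)(C)C(C)(C)C)C[C@@](C)(O[Si](C)(C)C(C)(C)C)[C@@H]3[C@@]24OC(C)(C)O[C@@H]14
F7 | step 11 | C8 triflate of the epimeric alcohol | FC(F)(F)S(=O)(=O)O[C@@H]1C[C@]2(C)[C@@H]3[C@@H](O[Si](C)(C)C(C)(C)C)C[C@@](C)(O[Si](C)(C)C(C)(C)C)[C@@H]3[C@@]24OC(C)(C)O[C@@H]14
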